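The indenone core is disconnected across its five-membered ring into an aryl bromide, a guaiazulenyl propyne and carbon monoxide. In one operation, a palladium-catalysed carbonylative annulation forms C3a–C3, C2–C1 and finally C1–C7a, closing the five-membered ring by acylation of the benzo C7a–H. It exploits that ketone carbon C1 lies between alkene carbon C2 and benzo carbon C7a and can come from CO, and that C7a–H is the only free position ortho to C3a, since C4 carries the (masked) formyl group. The precursors are the dioxolane of 2-bromo-5-(guaiazulen-3-yl)-4-methylbenzaldehyde and 3-(prop-1-ynyl)guaiazulene; acidic work-up unveils the aldehyde.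

Key step: step 6

Remark: "guaiazulen-3-yl" means 3,8-dimethyl-5-(propan-2-yl)azulen-1-yl (guaiazulene = 1,4-dimethyl-7-(propan-2-yl)azulene, bonded through C3); the indenone is numbered C1 (C=O), C2, C3, C3a, C4 to C7, C7a; the target has no stereocentre.

Step 1
Reactants: 1 guaiazulene
Product: 2 3-iodoguaiazulene (3-iodo-1,4-dimethyl-7-(propan-2-yl)azulene)
Conditions: NIS (1.0 equiv), CH2Cl2, 0 °C, dark; short filtration through basic alumina, used at once
Reagents that add atoms: N-iodosuccinimide, O=C1CCC(=O)N1I
Why: Electrophilic aromatic iodination should occur at C3, the most nucleophilic free position of the azulene five-membered ring, under neutral conditions.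

Step 2
Reactants: 2 3-iodoguaiazulene; 3 propyne
Product: 4 3-(prop-1-yn-1-yl)guaiazulene (1,4-dimethyl-7-(propan-2-yl)-3-(prop-1-yn-1-yl)azulene)
Conditions: propyne (ca. 1 M in THF, excess), PdCl2(PPh3)2 (3 mol %), CuI (5 mol %), Et3N, THF, rt, sealed vessel
Reagents that add atoms: none
Why: Sonogashira coupling of the azulenyl iodide with propyne should proceed at room temperature under amine conditions that the azulene tolerates.

Step 3
Reactants: 5 2-bromo-4-methylbenzaldehyde
Product: 6 2-bromo-5-iodo-4-methylbenzaldehyde
Conditions: NIS (1.1 equiv), TfOH, CH2Cl2, 0 °C to rt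
Reagents that add atoms: N-iodosuccinimide, O=C1CCC(=O)N1I
Why: Acid-activated electrophilic aromatic iodination should go to C5, which is ortho to methyl, para to bromine and meta to the formyl group, and less hindered than C3 between bromine and methyl.

Step 4
Reactants: 6 2-bromo-5-iodo-4-methylbenzaldehyde
Product: 7 2-(2-bromo-5-iodo-4-methylphenyl)-1,3-dioxolane
Conditions: ethylene glycol, p-TsOH (cat.), toluene, reflux, Dean–Stark
Reagents that add atoms: ethylene glycol, OCCO
Why: Acid-catalysed acetalisation with azeotropic removal of water masks the aldehyde, which would otherwise capture the vinylpalladium intermediate of step 6 in a Larock-type indenone closure.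

Step 5
Reactants: 7 2-(2-bromo-5-iodo-4-methylphenyl)-1,3-dioxolane; 1 guaiazulene
Product: 8 2-[2-bromo-5-(guaiazulen-3-yl)-4-methylphenyl]-1,3-dioxolane
Conditions: 1 (1.3 equiv), Pd(OAc)2 (5 mol %), KOAc (2 equiv), DMAc, 100 °C
Reagents that add atoms: none
Why: Palladium-catalysed direct C–H arylation of guaiazulene in a polar amide solvent with acetate should take place at its nucleophilic C3, and oxidative addition should select the aryl iodide over the hindered, unactivated aryl bromide.

Step 6
Reactants: 8 2-[2-bromo-5-(guaiazulen-3-yl)-4-methylphenyl]-1,3-dioxolane; 4 3-(prop-1-yn-1-yl)guaiazulene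
Product: 10 CNP0222726.0 (2,6-bis(guaiazulen-3-yl)-3,7-dimethyl-1-oxo-1H-indene-4-carbaldehyde), via dioxolane-protected indenone 9 (not isolated)
Conditions: 4 (1.5 equiv), Pd(PCy3)2 (10 mol %), CsOPiv (cesium pivalate, 2 equiv), CO (1 atm), DMF, 110 °C; then 1 M HCl, THF, rt
Reagents that add atoms: carbon monoxide, [C-]#[O+]; water, O
Why: Proposed new method: zerovalent palladium should insert into the C–Br bond of 8, the arylpalladium add syn across alkyne 4 with the aryl group going to the methyl-bearing carbon (C3a–C3) and palladium to the guaiazulenyl-bearing carbon, CO insert into the vinyl–palladium bond (C2–C1), and pivalate-assisted concerted metalation–deprotonation at C7a–H give a six-membered acylpalladacycle whose C–C reductive elimination forms C1–C7a; dilute acid then cleaves the dioxolane. The closest known reaction types are the carbonylative Larock-type annulation of internal alkynes with 2-iodophenols to coumarins (alkyne insertion ahead of CO insertion) and the palladium-catalysed cyclocarbonylation of 2-halobiaryls to fluorenones (acylpalladium closing onto an arene C–H); their merger into an indenone annulation of a plain aryl halide is the new element. The five-membered ring is closed by intramolecular C–H acylation, the cis arrangement of aryl group and acyl carbon that this needs being fixed by the syn carbopalladation; no stereocentre arises. Three selectivities are needed: alkyne before CO insertion, which rests on reversible aroylpalladium formation at 110 °C under 1 atm CO and on the slow acylpalladation of internal alkynes; the alkyne orientation, which the bulky electron-rich guaiazulenyl group secures by ending up next to palladium as aryl groups do in annulations of 1-arylpropynes; and the acylation site, which is unambiguous because C7a–H is the only C–H ortho to C3a, C4 being blocked by the dioxolane. The dioxolane also keeps the vinylpalladium from adding to a free formyl group.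

Compound list
1 | guaiazulene (1,4-dimethyl-7-(propan-2-yl)azulene) | c1cc(C)c2cc(C(C)C)ccc(C)c1-2 | starting material
2 | 3-iodoguaiazulene | Ic1cc(C)c2cc(C(C)C)ccc(C)c1-2 | intermediate
3 | propyne | CC#C | starting material
4 | 3-(prop-1-yn-1-yl)guaiazulene | CC#Cc1cc(C)c2cc(C(C)C)ccc(C)c1-2 | intermediate
5 | 2-bromo-4-methylbenzaldehyde | Cc1ccc(C=O)c(Br)c1 | starting material
6 | 2-bromo-5-iodo-4-methylbenzaldehyde | Cc1cc(Br)c(C=O)cc1I | intermediate
7 | 2-(2-bromo-5-iodo-4-methylphenyl)-1,3-dioxolane | Cc1cc(Br)c(C2OCCO2)cc1I | intermediate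
8 | 2-[2-bromo-5-(guaiazulen-3-yl)-4-methylphenyl]-1,3-dioxolane | Cc1cc(Br)c(C2OCCO2)cc1-c1cc(C)c2cc(C(C)C)ccc(C)c1-2 | intermediate
9 | 4-(1,3-dioxolan-2-yl)-2,6-bis(guaiazulen-3-yl)-3,7-dimethyl-1H-inden-1-one | CC1=C(c2cc(C)c3cc(C(C)C)ccc(C)c2-3)C(=O)c2c(C)c(-c3cc(C)c4cc(C(C)C)ccc(C)c3-4)cc(C3OCCO3)c21 | intermediate
10 | CNP0222726.0, 2,6-bis(guaiazulen-3-yl)-3,7-dimethyl-1-oxo-1H-indene-4-carbaldehyde | CC1=C(c2cc(C)c3cc(C(C)C)ccc(C)c2-3)C(=O)c2c(C)c(-c3cc(C)c4cc(C(C)C)ccc(C)c3-4)cc(C=O)c21 | target

Total step count: 6
Longest linear sequence: 4 steps (5 → 6 → 7 → 8 → 10; steps 3, 4, 5, 6)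

Steps most likely to fail

Step 6. CO may insert into the aryl–palladium bond before the alkyne does, so that the aroylpalladium adds to the alkyne and leads to the regioisomeric indenone or to open-chain products; the hindered C7a–H may also resist acylation. The fallback uses known reaction types and fixes the order of events by separating carbon–carbon bond formation from carbonylation. It sets out from 8 and 4. Bromine–magnesium exchange of 8 (i-PrMgCl·LiCl, THF, rt, assisted by the ortho dioxolane) should give chloro[2-(1,3-dioxolan-2-yl)-4-(guaiazulen-3-yl)-5-methylphenyl]magnesium F1, and transmetalation with ZnCl2 the arylzinc chloride F2. CoBr2-catalysed syn-arylzincation of 4 (MeCN/THF, rt) should place the aryl group on the methyl-bearing carbon and give the (Z)-alkenylzinc chloride F3, which I2 converts to the (Z)-alkenyl iodide F4 with aryl group and iodine cis. Palladium-catalysed cyclocarbonylation of F4 (Pd(PCy3)2, CsOPiv, CO 1 atm, DMF, 110 °C), the reaction type known from 2-iodobiaryls to fluorenones, then leaves vinylpalladium → acylpalladium → C7a–H acylation as the only path. The fallback comes back to the route at 9, which acidic work-up converts to 10.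

Step 5. Chemoselectivity may be lost through oxidative addition into the C–Br bond as well, giving double arylation, and regioselectivity on guaiazulene may drift to C2 or to the C4 methyl group. The fallback fixes both by using a preformed azulenyl nucleophile at room temperature. It sets out from 2 and 7. Iodine–magnesium exchange of 2 (i-PrMgCl·LiCl, THF, −40 °C) should give chloro(guaiazulen-3-yl)magnesium F5, and ZnCl2 the chloro(guaiazulen-3-yl)zinc F6. Negishi coupling of F6 with 7 (Pd(PPh3)4, THF, rt) should engage only the C–I bond. The fallback comes back to the route at 8.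

Step 2. The labile iodide 2 may decompose (loss of iodine, oxidative dimerisation) faster than it couples, and the alkyne may homocouple. The fallback avoids any azulenyl halide. It sets out from 1. Vilsmeier–Haack reaction (POCl3, DMF, 0 °C) should give the iminium salt N-[(guaiazulen-3-yl)methylidene]-N-methylmethanaminium chloride F7, hydrolysed with aqueous NaOH to guaiazulene-3-carbaldehyde F8. Corey–Fuchs olefination (CBr4, PPh3, CH2Cl2, 0 °C) should give 3-(2,2-dibromoethenyl)guaiazulene F9. n-BuLi (2.1 equiv, THF, −78 °C) should give lithium 2-(guaiazulen-3-yl)ethyn-1-ide F10, which MeI methylates in the same flask. The fallback comes back to the route at 4.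

Further compounds
F1 | step 6 | chloro[2-(1,3-dioxolan-2-yl)-4-(guaiazulen-3-yl)-5-methylphenyl]magnesium | Cc1cc([Mg]Cl)c(C2OCCO2)cc1-c1cc(C)c2cc(C(C)C)ccc(C)c1-2
F2 | step 6 | chloro[2-(1,3-dioxolan-2-yl)-4-(guaiazulen-3-yl)-5-methylphenyl]zinc | Cc1cc([Zn]Cl)c(C2OCCO2)cc1-c1cc(C)c2cc(C(C)C)ccc(C)c1-2
F3 | step 6 | chloro{(1Z)-2-[2-(1,3-dioxolan-2-yl)-4-(guaiazulen-3-yl)-5-methylphenyl]-1-(guaiazulen-3-yl)prop-1-en-1-yl}zinc | C/C(c1cc(C)c(-c2cc(C)c3cc(C(C)C)ccc(C)c2-3)cc1C1OCCO1)=C(/[Zn]Cl)c1cc(C)c2cc(C(C)C)ccc(C)c1-2
F4 | step 6 | 3-{(1Z)-2-[2-(1,3-dioxolan-2-yl)-4-(guaiazulen-3-yl)-5-methylphenyl]-1-iodoprop-1-en-1-yl}guaiazulene | C/C(c1cc(C)c(-c2cc(C)c3cc(C(C)C)ccc(C)c2-3)cc1C1OCCO1)=C(/I)c1cc(C)c2cc(C(C)C)ccc(C)c1-2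
F5 | step 5 | chloro(guaiazulen-3-yl)magnesium | Cl[Mg]c1cc(C)c2cc(C(C)C)ccc(C)c1-2
F6 | step 5 | chloro(guaiazulen-3-yl)zinc | Cl[Zn]c1cc(C)c2cc(C(C)C)ccc(C)c1-2
F7 | step 2 | N-[(guaiazulen-3-yl)methylidene]-N-methylmethanaminium chloride | C[N+](C)=Cc1cc(C)c2cc(C(C)C)ccc(C)c1-2.[Cl-]
F8 | step 2 | guaiazulene-3-carbaldehyde | O=Cc1cc(C)c2cc(C(C)C)ccc(C)c1-2
F9 | step 2 | 3-(2,2-dibromoethenyl)guaiazulene | BrC(Br)=Cc1cc(C)c2cc(C(C)C)ccc(C)c1-2
F10 | step 2 | lithium 2-(guaiazulen-3-yl)ethyn-1-ide | [Li]C#Cc1cc(C)c2cc(C(C)C)ccc(C)c1-2
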